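## Retrosynthetic overview

1. Feature: in each half the pyran carbon C4 is bonded to C4a, the direct neighbour of the O1-bearing C8a, and C8a stands para to the C6 hydroxyl. Such a chroman is the ring-expanded isomer of a five-membered spiro ether whose C4 still hangs on C8a of a cyclohexadienone.
2. After ester hydrolysis, C4-C4a and C4'-C4a' are disconnected together (twofold dienone-phenol shift) to the bis(1-oxaspiro[4.5]decadienone) 30, joined through C5-C5'.
3. O1-C8a and O1'-C8a' go back to a 2,2'-biphenol with two tertiary carbinols (twofold PhI(OAc)2 dearomatisation). C5-C5' goes back to an (R)-boronate and an (S)-bromide, coupled while each ring carries only one ortho group.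
4. Each half comes from one arene, silylated 2-bromo-4-iodo-5-methylphenol (C-I for the side chain, C-Br kept for the biaryl). Its partner is the 9-BBN adduct of (R)- or (S)-linalool extended by SeO2 oxidation, two-carbon homologation and Still-Gennari olefination.
5. Ring order: arenes bought; both five-membered spiro ethers in step 20; both pyrans, with both arenes restored, in step 21.

Key step: step 21

Assumption 1: the target structure fixes no sense for the C5-C5' axis. Because the halves are mirror images at C2/C2', the two axial forms of the (2S,2'R) compound are enantiomers, so the route should give one diastereomer, racemic in the axis.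

Assumption 2: both linalool antipodes are bought in high enantiomeric purity. Any minor antipode ends partly in the same (S,R) compound and partly in (R,R)/(S,S) diastereomers, to be removed at 31, where the fixed axis makes them distinct.

## Route

Step 1
Reactants: 1 4-iodo-3-methylphenol
Product: 2 2-bromo-4-iodo-5-methylphenol
Conditions: NBS (1.0 equiv), MeCN, 0 °C
Reagents that add atoms: N-bromosuccinimide, O=C1CCC(=O)N1Br
Why: Electrophilic aromatic bromination goes ortho to the hydroxyl because para is taken by iodine, and it goes to the open C6 rather than the C2 site squeezed between OH and CH3, so the biaryl halogen is set before any alkene is present.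

Step 2
Reactants: 2 2-bromo-4-iodo-5-methylphenol
Product: 3 (2-bromo-4-iodo-5-methylphenoxy)triisopropylsilane
Conditions: TIPSCl, imidazole, DMF, rt
Reagents that add atoms: triisopropylsilyl chloride, CC(C)[Si](Cl)(C(C)C)C(C)C
Why: Standard phenol silylation gives a bulky aryl silyl ether that should withstand the phosphate and acetate bases of the later couplings and leaves with fluoride.

Step 3
Reactants: 4 (R)-linalool
Product: 5 (R)-linalool triethylsilyl ether
Conditions: TESOTf, 2,6-lutidine, CH2Cl2, -78 → 0 °C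
Reagents that add atoms: triethylsilyl triflate, CC[Si](CC)(CC)OS(=O)(=O)C(F)(F)F
Why: Silyl triflate silylation of a hindered tertiary alcohol under lutidine buffering leaves the C-O bond untouched, so the (R) centre is retained and the OH is masked against carbanions, i-Bu2AlH and 9-BBN.

Step 4
Reactants: 5 (R)-linalool triethylsilyl ether
Product: 7 (2E,6R)-2,6-dimethyl-6-(triethylsilyloxy)octa-2,7-dien-1-ol, via (R)-enal 6 (not isolated)
Conditions: SeO2 (0.3 equiv), t-BuOOH, salicylic acid (cat.), CH2Cl2, 0 °C → rt; then NaBH4, MeOH, 0 °C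
Reagents that add atoms: tert-butyl hydroperoxide, CC(C)(C)OO (terminal oxygen source, relayed by SeO2, O=[Se]=O)
Why: Riley allylic oxidation (ene reaction, then [2,3]-shift) attacks the gem-dimethyl end of the trisubstituted alkene and gives the (E)-CH2OH selectively, the vinyl group has no allylic hydrogen, and NaBH4 returns over-oxidised enal 6 to the alcohol by 1,2-reduction.

Step 5
Reactants: 7 (2E,6R)-2,6-dimethyl-6-(triethylsilyloxy)octa-2,7-dien-1-ol
Product: 8 (3R,6E)-8-bromo-3,7-dimethyl-3-(triethylsilyloxy)octa-1,6-diene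
Conditions: CBr4, PPh3, 2,6-lutidine (cat.), CH2Cl2, 0 °C
Reagents that add atoms: carbon tetrabromide, BrC(Br)(Br)Br
Why: The Appel reaction replaces a primary allylic OH by SN2 under near-neutral conditions, without allylic transposition, E/Z change or loss of the silyl ether.

Step 6
Reactants: 8 (3R,6E)-8-bromo-3,7-dimethyl-3-(triethylsilyloxy)octa-1,6-diene
Product: 9 (4E,8R)-4,8-dimethyl-8-(triethylsilyloxy)deca-4,9-dienenitrile
Conditions: MeCN (4 equiv), n-BuLi (3.8 equiv), THF, -78 °C; then 8, -78 → -40 °C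
Reagents that add atoms: acetonitrile, CC#N
Why: SN2 alkylation of lithioacetonitrile with a primary allylic bromide adds the two missing carbons C6' and C7', and the excess of carbanion suppresses double alkylation.

Step 7
Reactants: 9 (4E,8R)-4,8-dimethyl-8-(triethylsilyloxy)deca-4,9-dienenitrile
Product: 11 (4E,8R)-4,8-dimethyl-8-(triethylsilyloxy)deca-4,9-dienal, via N-aluminio imine 10 (not isolated)
Conditions: i-Bu2AlH (1.2 equiv), toluene, -78 °C; then aq. tartaric acid, 0 °C
Reagents that add atoms: water, O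
Why: Partial reduction of a nitrile stops at the N-aluminio imine, which takes up no second hydride and is hydrolysed to the aldehyde only on mildly acidic work-up.

Step 8
Reactants: 11 (4E,8R)-4,8-dimethyl-8-(triethylsilyloxy)deca-4,9-dienal; 12 methyl 2-[bis(2,2,2-trifluoroethoxy)phosphoryl]propanoate
Product: 13 methyl (2Z,6E,10R)-2,6,10-trimethyl-10-(triethylsilyloxy)dodeca-2,6,11-trienoate
Conditions: 12, KN(SiMe3)2, 18-crown-6, THF, -78 °C
Reagents that add atoms: phosphonate 12, COC(=O)C(C)P(=O)(OCC(F)(F)F)OCC(F)(F)F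
Why: In the Still-Gennari olefination the electron-poor trifluoroethyl phosphonate with a dissociated potassium counter-ion makes elimination faster than equilibration of the adducts, which gives the (Z)-2-methyl enoate required at C7'=C8'.

Step 9
Reactants: 13 methyl (2Z,6E,10R)-2,6,10-trimethyl-10-(triethylsilyloxy)dodeca-2,6,11-trienoate; 3 (2-bromo-4-iodo-5-methylphenoxy)triisopropylsilane
Product: 15 methyl (2Z,6E,10R)-12-[5-bromo-2-methyl-4-(triisopropylsilyloxy)phenyl]-2,6,10-trimethyl-10-(triethylsilyloxy)dodeca-2,6-dienoate, via (S)-B-alkyl-9-BBN 14 (not isolated)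
Conditions: 9-BBN (1.2 equiv), THF, 0 °C → rt; then 3, PdCl2(dppf) (5 mol %), aq. K3PO4, THF/DMF, rt
Reagents that add atoms: 9-borabicyclo[3.3.1]nonane, C1CC2CCCC(C1)B2 (its boron unit is carried by 14 only)
Why: In this Brown hydroboration and B-alkyl Suzuki-Miyaura coupling, 9-BBN adds anti-Markovnikov to the only monosubstituted alkene and spares the trisubstituted alkenes and the ester, and zerovalent palladium inserts into C-I at room temperature well before the electron-rich, silyloxy-flanked C-Br, so the C4-C8a bond forms and the bromide is kept.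

Step 10
Reactants: 15 (R)-aryl bromide from step 9
Product: 16 methyl (2Z,6E,10R)-2,6,10-trimethyl-12-[2-methyl-5-(4,4,5,5-tetramethyl-1,3,2-dioxaborolan-2-yl)-4-(triisopropylsilyloxy)phenyl]-10-(triethylsilyloxy)dodeca-2,6-dienoate
Conditions: B2pin2, PdCl2(dppf) (5 mol %), KOAc, dioxane, 85 °C
Reagents that add atoms: bis(pinacolato)diboron, CC1(C)OB(OC1(C)C)B1OC(C)(C)C(C)(C)O1
Why: Miyaura borylation with the weak base KOAc converts the aryl bromide to the pinacol boronate without biaryl formation and tolerates esters, alkenes and silyl ethers.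

Step 11
Reactants: 17 (S)-linalool
Product: 18 (S)-linalool triethylsilyl ether
Conditions: TESOTf, 2,6-lutidine, CH2Cl2, -78 → 0 °C
Reagents that add atoms: triethylsilyl triflate, CC[Si](CC)(CC)OS(=O)(=O)C(F)(F)F
Why: The same buffered silyl triflate silylation as in step 3 retains the (S) centre because the C-O bond is not touched.

Step 12
Reactants: 18 (S)-linalool triethylsilyl ether
Product: 20 (2E,6S)-2,6-dimethyl-6-(triethylsilyloxy)octa-2,7-dien-1-ol, via (S)-enal 19 (not isolated)
Conditions: SeO2 (0.3 equiv), t-BuOOH, salicylic acid (cat.), CH2Cl2, 0 °C → rt; then NaBH4, MeOH, 0 °C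
Reagents that add atoms: tert-butyl hydroperoxide, CC(C)(C)OO (terminal oxygen source, relayed by SeO2, O=[Se]=O)
Why: Riley allylic oxidation is (E)-selective at the gem-dimethyl terminus, and the borohydride treatment converges enal 19 onto the alcohol.

Step 13
Reactants: 20 (2E,6S)-2,6-dimethyl-6-(triethylsilyloxy)octa-2,7-dien-1-ol
Product: 21 (3S,6E)-8-bromo-3,7-dimethyl-3-(triethylsilyloxy)octa-1,6-diene
Conditions: CBr4, PPh3, 2,6-lutidine (cat.), CH2Cl2, 0 °C
Reagents that add atoms: carbon tetrabromide, BrC(Br)(Br)Br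
Why: The Appel reaction substitutes the primary allylic alcohol by SN2 without transposition.

Step 14
Reactants: 21 (3S,6E)-8-bromo-3,7-dimethyl-3-(triethylsilyloxy)octa-1,6-diene
Product: 22 (4E,8S)-4,8-dimethyl-8-(triethylsilyloxy)deca-4,9-dienenitrile
Conditions: MeCN (4 equiv), n-BuLi (3.8 equiv), THF, -78 °C; then 21, -78 → -40 °C
Reagents that add atoms: acetonitrile, CC#N
Why: SN2 alkylation of excess lithioacetonitrile with the primary allylic bromide gives the two-carbon homologue.

Step 15
Reactants: 22 (4E,8S)-4,8-dimethyl-8-(triethylsilyloxy)deca-4,9-dienenitrile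
Product: 24 (4E,8S)-4,8-dimethyl-8-(triethylsilyloxy)deca-4,9-dienal, via N-aluminio imine 23 (not isolated)
Conditions: i-Bu2AlH (1.2 equiv), toluene, -78 °C; then aq. tartaric acid, 0 °C
Reagents that add atoms: water, O
Why: Partial nitrile reduction halts at the N-aluminio imine, and hydrolysis on work-up releases the aldehyde.

Step 16
Reactants: 24 (4E,8S)-4,8-dimethyl-8-(triethylsilyloxy)deca-4,9-dienal; 12 methyl 2-[bis(2,2,2-trifluoroethoxy)phosphoryl]propanoate
Product: 25 methyl (2Z,6E,10S)-2,6,10-trimethyl-10-(triethylsilyloxy)dodeca-2,6,11-trienoate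
Conditions: 12, KN(SiMe3)2, 18-crown-6, THF, -78 °C
Reagents that add atoms: phosphonate 12, COC(=O)C(C)P(=O)(OCC(F)(F)F)OCC(F)(F)F
Why: The Still-Gennari olefination under kinetic control gives the (Z)-2-methyl enoate.

Step 17
Reactants: 25 methyl (2Z,6E,10S)-2,6,10-trimethyl-10-(triethylsilyloxy)dodeca-2,6,11-trienoate; 3 (2-bromo-4-iodo-5-methylphenoxy)triisopropylsilane
Product: 27 methyl (2Z,6E,10S)-12-[5-bromo-2-methyl-4-(triisopropylsilyloxy)phenyl]-2,6,10-trimethyl-10-(triethylsilyloxy)dodeca-2,6-dienoate, via (R)-B-alkyl-9-BBN 26 (not isolated)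
Conditions: 9-BBN (1.2 equiv), THF, 0 °C → rt; then 3, PdCl2(dppf) (5 mol %), aq. K3PO4, THF/DMF, rt
Reagents that add atoms: 9-borabicyclo[3.3.1]nonane, C1CC2CCCC(C1)B2 (its boron unit is carried by 26 only)
Why: Brown hydroboration of the vinyl group and B-alkyl Suzuki-Miyaura coupling at the C-I bond proceed as in step 9, with the C-Br bond left for the pairing.

Step 18
Reactants: 16 (R)-aryl boronate; 27 (S)-aryl bromide
Product: 28 dimethyl (2Z,2'Z,6E,6'E,10S,10'R)-12,12'-[4,4'-dimethyl-6,6'-bis(triisopropylsilyloxy)biphenyl-3,3'-diyl]bis[2,6,10-trimethyl-10-(triethylsilyloxy)dodeca-2,6-dienoate]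
Conditions: Pd(OAc)2 (5 mol %), SPhos (10 mol %), K3PO4, toluene/H2O, 70 °C
Reagents that add atoms: none
Why: In this Suzuki-Miyaura biaryl coupling with a bulky biarylphosphine each partner has a single group (OTIPS) next to the reacting carbon, so C5-C5' forms as an ordinary di-ortho-substituted biaryl, and one (R)-boronate with one (S)-bromide fixes the heterochiral pairing.

Step 19
Reactants: 28 fully silylated biaryl
Product: 29 dimethyl (2Z,2'Z,6E,6'E,10S,10'R)-12,12'-(6,6'-dihydroxy-4,4'-dimethylbiphenyl-3,3'-diyl)bis(10-hydroxy-2,6,10-trimethyldodeca-2,6-dienoate)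
Conditions: Bu4NF/AcOH (1:1, 8 equiv), THF, 0 °C → rt
Reagents that add atoms: none
Why: Fluoride desilylation driven by the Si-F bond frees both phenols and both tertiary alcohols in one operation, and the acetic acid buffer keeps phenoxide and fluoride basicity away from the methyl esters.

Step 20
Reactants: 29 biphenol bis(carbinol)
Product: 30 (2S,2'R)-bis(spiro ether dienone) bis(methyl ester): two 2,6-dimethyl-8-oxo-1-oxaspiro[4.5]deca-6,9-diene units joined C9-C9' (C5-C5' in chroman numbering), each with the (3E,7Z)-8-methoxycarbonyl-4-methylnona-3,7-dienyl chain on C2, spiro centres undefined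
Conditions: PhI(OAc)2 (2.3 equiv), (CF3)2CHOH/CH2Cl2, 0 °C
Reagents that add atoms: none
Why: Oxidative dearomatisation of a para-alkylphenol by trivalent iodine makes each para carbon C8a electrophilic after ligand exchange at the phenol oxygen and loss of PhI, the tethered tertiary hydroxyl captures it by a five-membered (5-exo) closure ahead of the non-nucleophilic fluoroalcohol and the isolated alkenes, and the spiro centres need no control because step 21 erases them.

Step 21
Reactants: 30 (2S,2'R)-bis(spiro ether dienone) bis(methyl ester)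
Product: 31 dimethyl (2Z,2'Z,6E,6'E)-9,9'-[(2S,2'R)-6,6'-dihydroxy-2,2',8,8'-tetramethyl-5,5'-bichroman-2,2'-diyl]bis(2,6-dimethylnona-2,6-dienoate)
Conditions: BF3·OEt2 (6 equiv), CH2Cl2, -40 → 0 °C; aq. NaHCO3
Reagents that add atoms: none
Why: BF3 binds each dienone oxygen and turns the ring into a boron-oxy pentadienyl cation with charge on C4a and C8, the two neighbours of the spiro carbon C8a, after which the C4 methylene moves by a 1,2-shift from C8a to C4a and loss of the C4a proton gives back the arene (acid-induced dienone-phenol rearrangement, known for 1-oxaspiro[4.5]deca-6,9-dien-8-ones, which give 6-hydroxychromans, and run here on both halves of one molecule). Each pyran is closed by ring expansion and not by cyclisation: the five-membered ring O1-C2-C3-C4-C8a takes C4a in between C4 and C8a, so no C-O bond is made or broken. Carbon migrates in preference to oxygen because the shift of C4 leaves the charge on C8a as an O1-stabilised oxocarbenium ion, whereas a shift of O1 would leave only an allyl cation. A shift toward C8 builds a quaternary carbon with no proton to lose, so that cation can only return, and irreversible aromatisation drains the material through C4a. No carbon stereocentre is formed, the undefined spiro centres vanish so that all diastereomers of 30 converge, C2 and C2' keep the configurations of the two linalools, and the C5-C5' axis becomes tetra-ortho hindered only now, its two senses being enantiomers. Low temperature, enough BF3 to saturate the two esters as well, and short contact are needed to spare the tertiary C2-O1 bonds, the trisubstituted alkenes and the (Z)-enoates.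

Step 22
Reactants: 31 dimethyl ester of the target
Product: 32 CNP0282703.1, (2Z,2'Z,6E,6'E)-9,9'-[(2S,2'R)-6,6'-dihydroxy-2,2',8,8'-tetramethyl-5,5'-bichroman-2,2'-diyl]bis(2,6-dimethylnona-2,6-dienoic acid)
Conditions: LiOH (10 equiv), degassed THF/MeOH/H2O, Ar, rt → 40 °C; then 1 M HCl to pH 3
Reagents that add atoms: lithium hydroxide, [Li+].[OH-]
Why: Saponification (acyl substitution by hydroxide) cleaves both methyl esters, mild temperature avoids Z to E drift of the 2-methyl enoates, and exclusion of air protects the electron-rich chromanolates.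

## Compound list

1 | 4-iodo-3-methylphenol | Cc1cc(O)ccc1I | starting material
2 | 2-bromo-4-iodo-5-methylphenol | Cc1cc(O)c(Br)cc1I | intermediate
3 | (2-bromo-4-iodo-5-methylphenoxy)triisopropylsilane | Cc1cc(O[Si](C(C)C)(C(C)C)C(C)C)c(Br)cc1I | intermediate
4 | (R)-linalool | C=C[C@](C)(O)CCC=C(C)C | starting material
5 | (R)-linalool triethylsilyl ether | C=C[C@](C)(O[Si](CC)(CC)CC)CCC=C(C)C | intermediate
6 | (2E,6R)-2,6-dimethyl-6-(triethylsilyloxy)octa-2,7-dienal | C=C[C@](C)(O[Si](CC)(CC)CC)CC/C=C(\C)C=O | intermediate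
7 | (2E,6R)-2,6-dimethyl-6-(triethylsilyloxy)octa-2,7-dien-1-ol | C=C[C@](C)(O[Si](CC)(CC)CC)CC/C=C(\C)CO | intermediate
8 | (3R,6E)-8-bromo-3,7-dimethyl-3-(triethylsilyloxy)octa-1,6-diene | C=C[C@](C)(O[Si](CC)(CC)CC)CC/C=C(\C)CBr | intermediate
9 | (4E,8R)-4,8-dimethyl-8-(triethylsilyloxy)deca-4,9-dienenitrile | C=C[C@](C)(O[Si](CC)(CC)CC)CC/C=C(\C)CCC#N | intermediate
10 | N-(diisobutylaluminio) imine of 11 | C=C[C@](C)(O[Si](CC)(CC)CC)CC/C=C(\C)CCC=N[Al](CC(C)C)CC(C)C | intermediate
11 | (4E,8R)-4,8-dimethyl-8-(triethylsilyloxy)deca-4,9-dienal | C=C[C@](C)(O[Si](CC)(CC)CC)CC/C=C(\C)CCC=O | intermediate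
12 | methyl 2-[bis(2,2,2-trifluoroethoxy)phosphoryl]propanoate | COC(=O)C(C)P(=O)(OCC(F)(F)F)OCC(F)(F)F | starting material
13 | methyl (2Z,6E,10R)-2,6,10-trimethyl-10-(triethylsilyloxy)dodeca-2,6,11-trienoate | C=C[C@](C)(O[Si](CC)(CC)CC)CC/C=C(\C)CC/C=C(/C)C(=O)OC | intermediate
14 | (S)-B-alkyl-9-BBN adduct of 13 | C1CC2CCCC(C1)B2CC[C@](C)(O[Si](CC)(CC)CC)CC/C=C(\C)CC/C=C(/C)C(=O)OC | intermediate
15 | methyl (2Z,6E,10R)-12-[5-bromo-2-methyl-4-(triisopropylsilyloxy)phenyl]-2,6,10-trimethyl-10-(triethylsilyloxy)dodeca-2,6-dienoate | Cc1cc(O[Si](C(C)C)(C(C)C)C(C)C)c(Br)cc1CC[C@](C)(O[Si](CC)(CC)CC)CC/C=C(\C)CC/C=C(/C)C(=O)OC | intermediate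
16 | (R)-aryl pinacol boronate from 15 | Cc1cc(O[Si](C(C)C)(C(C)C)C(C)C)c(B2OC(C)(C)C(C)(C)O2)cc1CC[C@](C)(O[Si](CC)(CC)CC)CC/C=C(\C)CC/C=C(/C)C(=O)OC | intermediate
17 | (S)-linalool | C=C[C@@](C)(O)CCC=C(C)C | starting material
18 | (S)-linalool triethylsilyl ether | C=C[C@@](C)(O[Si](CC)(CC)CC)CCC=C(C)C | intermediate
19 | (2E,6S)-2,6-dimethyl-6-(triethylsilyloxy)octa-2,7-dienal | C=C[C@@](C)(O[Si](CC)(CC)CC)CC/C=C(\C)C=O | intermediate
20 | (2E,6S)-2,6-dimethyl-6-(triethylsilyloxy)octa-2,7-dien-1-ol | C=C[C@@](C)(O[Si](CC)(CC)CC)CC/C=C(\C)CO | intermediate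
21 | (3S,6E)-8-bromo-3,7-dimethyl-3-(triethylsilyloxy)octa-1,6-diene | C=C[C@@](C)(O[Si](CC)(CC)CC)CC/C=C(\C)CBr | intermediate
22 | (4E,8S)-4,8-dimethyl-8-(triethylsilyloxy)deca-4,9-dienenitrile | C=C[C@@](C)(O[Si](CC)(CC)CC)CC/C=C(\C)CCC#N | intermediate
23 | N-(diisobutylaluminio) imine of 24 | C=C[C@@](C)(O[Si](CC)(CC)CC)CC/C=C(\C)CCC=N[Al](CC(C)C)CC(C)C | intermediate
24 | (4E,8S)-4,8-dimethyl-8-(triethylsilyloxy)deca-4,9-dienal | C=C[C@@](C)(O[Si](CC)(CC)CC)CC/C=C(\C)CCC=O | intermediate
25 | methyl (2Z,6E,10S)-2,6,10-trimethyl-10-(triethylsilyloxy)dodeca-2,6,11-trienoate | C=C[C@@](C)(O[Si](CC)(CC)CC)CC/C=C(\C)CC/C=C(/C)C(=O)OC | intermediate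
26 | (R)-B-alkyl-9-BBN adduct of 25 | C1CC2CCCC(C1)B2CC[C@@](C)(O[Si](CC)(CC)CC)CC/C=C(\C)CC/C=C(/C)C(=O)OC | intermediate
27 | methyl (2Z,6E,10S)-12-[5-bromo-2-methyl-4-(triisopropylsilyloxy)phenyl]-2,6,10-trimethyl-10-(triethylsilyloxy)dodeca-2,6-dienoate | Cc1cc(O[Si](C(C)C)(C(C)C)C(C)C)c(Br)cc1CC[C@@](C)(O[Si](CC)(CC)CC)CC/C=C(\C)CC/C=C(/C)C(=O)OC | intermediate
28 | fully silylated (10S,10'R)-biaryl bis(methyl ester) | Cc1cc(O[Si](C(C)C)(C(C)C)C(C)C)c(-c2cc(CC[C@@](C)(O[Si](CC)(CC)CC)CC/C=C(\C)CC/C=C(/C)C(=O)OC)c(C)cc2O[Si](C(C)C)(C(C)C)C(C)C)cc1CC[C@](C)(O[Si](CC)(CC)CC)CC/C=C(\C)CC/C=C(/C)C(=O)OC | intermediate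
29 | (10S,10'R)-biphenol bis(tertiary carbinol) bis(methyl ester) | Cc1cc(O)c(-c2cc(CC[C@@](C)(O)CC/C=C(\C)CC/C=C(/C)C(=O)OC)c(C)cc2O)cc1CC[C@](C)(O)CC/C=C(\C)CC/C=C(/C)C(=O)OC | intermediate
30 | (2S,2'R)-bis(spiro ether dienone) bis(methyl ester), spiro centres undefined | C/C(=C/CC/C(C)=C/CC[C@@]1(C)CCC2(O1)C(C)=CC(=O)C(=C2)C2=CC3(CC[C@@](C)(CC/C=C(\C)CC/C=C(/C)C(=O)OC)O3)C(C)=CC2=O)C(=O)OC | intermediate
31 | dimethyl ester of the target, (2S,2'R)-5,5'-bichroman | C/C(=C/CC/C(C)=C/CC[C@@]1(C)CCc2c(c(C)cc(O)c2-c2c(O)cc(C)c3c2CC[C@@](C)(CC/C=C(\C)CC/C=C(/C)C(=O)OC)O3)O1)C(=O)OC | intermediate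
32 | CNP0282703.1, (2S,2'R)-5,5'-bichroman diacid | C/C(=C/CC/C(C)=C/CC[C@@]1(C)CCc2c(c(C)cc(O)c2-c2c(O)cc(C)c3c2CC[C@@](C)(CC/C=C(\C)CC/C=C(/C)C(=O)O)O3)O1)C(=O)O | target

## Step count and risks

Total step count: 22.
Longest linear sequence: 13 (steps 3 to 10, then 18 to 22).

**Step 21.**
- Risks: the Lewis acid may ionise the tertiary C2-O1 bonds, with loss of configuration or elimination. Released protons may start cyclisation of the trisubstituted alkenes. The phenol freed by the first shift may reversibly capture C4a' of the remaining dienone. The second shift may stall as crowding builds around C5-C5'.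
- Fallback: it sets out from 27 and 15 and comes back at 31. The ring expansion is moved to the monomers, where it is the plain single case, and the biaryl bond is made last.
- (S) series: Bu4NF/AcOH frees 27 to the (S)-bromophenol carbinol F1. PhI(OAc)2 in (CF3)2CHOH gives the (S)-bromo spiro dienone F2. BF3·OEt2 gives the (S)-5-bromo-6-chromanol F3. MOMCl/i-Pr2NEt gives the (S)-bromochroman MOM ether F4.
- (R) series: the same four operations turn 15 into the (R)-bromophenol carbinol F5, the (R)-bromo spiro dienone F6, the (R)-5-bromo-6-chromanol F7 and the (R)-bromochroman MOM ether F8. Miyaura borylation (B2pin2, Pd(OAc)2, SPhos, KOAc, dioxane) then gives the (R)-chroman boronate F9.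
- Pairing: a Suzuki-Miyaura coupling under conditions made for tetra-ortho-substituted biaryls (Pd(OAc)2, BI-DIME ligand, K3PO4, toluene, 100 °C) joins F4 and F9 to the bichroman bis(MOM) ether F10. Dilute HCl in MeOH at rt then releases 31.

**Step 20.**
- Risks: the free 2,2'-biphenol may undergo intermolecular oxidative coupling or over-oxidation. The second dearomatisation may lag once the first ring has become an electron-poor dienone. Solvent or acetate may be trapped at C8a.
- Fallback: it sets out from 27 and 16 and comes back at 30. The two oxidations are separated so that each is run on a single phenol.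
- Sequence: 27 is desilylated to the (S)-bromophenol carbinol F1 and oxidised to the (S)-bromo spiro dienone F2, as above. The alpha-bromo dienone is coupled as a vinyl bromide with boronate 16 (PdCl2(dppf), aq. K3PO4, THF, rt → 40 °C) to the silylated aryl spiro dienone F11. Bu4NF/AcOH gives the phenol carbinol spiro dienone F12. One equivalent of PhI(OAc)2 in (CF3)2CHOH closes the second spiro ether to 30.

**Step 18.**
- Risks: the electron-rich ortho-silyloxy boronate may protodeborylate. Base may strip the aryl silyl ethers before coupling. Transmetalation may be slow between two silyloxy-flanked partners.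
- Fallback: it sets out from 15 and 27 and comes back at 28. The nucleophile is changed from boron to tin, so that no base is present.
- Sequence: 15 with Me3SnSnMe3 and Pd(PPh3)4 in toluene at 100 °C gives the (R)-arylstannane F13. This is joined to 27 by a copper-assisted Stille coupling (Pd(PPh3)4, CuCl, LiCl, DMSO, 60 °C).

## Further compounds

F1 | step 21 | (S)-bromophenol carbinol, methyl (2Z,6E,10S)-12-(5-bromo-4-hydroxy-2-methylphenyl)-10-hydroxy-2,6,10-trimethyldodeca-2,6-dienoate | Cc1cc(O)c(Br)cc1CC[C@@](C)(O)CC/C=C(\C)CC/C=C(/C)C(=O)OC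
F2 | step 21 | (S)-bromo spiro dienone, methyl (2Z,6E)-9-[(2S)-9-bromo-2,6-dimethyl-8-oxo-1-oxaspiro[4.5]deca-6,9-dien-2-yl]-2,6-dimethylnona-2,6-dienoate, spiro centre undefined | CC1=CC(=O)C(Br)=CC12CC[C@](C)(CC/C=C(\C)CC/C=C(/C)C(=O)OC)O2
F3 | step 21 | (S)-5-bromo-6-chromanol, methyl (2Z,6E)-9-[(2S)-5-bromo-6-hydroxy-2,8-dimethylchroman-2-yl]-2,6-dimethylnona-2,6-dienoate | Oc1cc(C)c2c(c1Br)CC[C@](C)(CC/C=C(\C)CC/C=C(/C)C(=O)OC)O2
F4 | step 21 | (S)-bromochroman MOM ether | COCOc1cc(C)c2c(c1Br)CC[C@](C)(CC/C=C(\C)CC/C=C(/C)C(=O)OC)O2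
F5 | step 21 | (R)-bromophenol carbinol, methyl (2Z,6E,10R)-12-(5-bromo-4-hydroxy-2-methylphenyl)-10-hydroxy-2,6,10-trimethyldodeca-2,6-dienoate | Cc1cc(O)c(Br)cc1CC[C@](C)(O)CC/C=C(\C)CC/C=C(/C)C(=O)OC
F6 | step 21 | (R)-bromo spiro dienone, spiro centre undefined | CC1=CC(=O)C(Br)=CC12CC[C@@](C)(CC/C=C(\C)CC/C=C(/C)C(=O)OC)O2
F7 | step 21 | (R)-5-bromo-6-chromanol | Oc1cc(C)c2c(c1Br)CC[C@@](C)(CC/C=C(\C)CC/C=C(/C)C(=O)OC)O2
F8 | step 21 | (R)-bromochroman MOM ether | COCOc1cc(C)c2c(c1Br)CC[C@@](C)(CC/C=C(\C)CC/C=C(/C)C(=O)OC)O2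
F9 | step 21 | (R)-chroman boronate, 5-pinacolboryl analogue of F8 | COCOc1cc(C)c2c(c1B3OC(C)(C)C(C)(C)O3)CC[C@@](C)(CC/C=C(\C)CC/C=C(/C)C(=O)OC)O2
F10 | step 21 | bichroman bis(MOM) ether, 6,6'-bis(methoxymethyl) ether of 31 | C/C(=C/CC/C(C)=C/CC[C@@]1(C)CCc2c(c(C)cc(OCOC)c2-c2c(OCOC)cc(C)c3c2CC[C@@](C)(CC/C=C(\C)CC/C=C(/C)C(=O)OC)O3)O1)C(=O)OC
F11 | step 20 | silylated aryl spiro dienone, (S)-spiro dienone half joined to the silylated (R)-arene half | CC1=CC(=O)C(c3cc(CC[C@](C)(O[Si](CC)(CC)CC)CC/C=C(\C)CC/C=C(/C)C(=O)OC)c(C)cc3O[Si](C(C)C)(C(C)C)C(C)C)=CC12CC[C@](C)(CC/C=C(\C)CC/C=C(/C)C(=O)OC)O2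
F12 | step 20 | phenol carbinol spiro dienone, desilylated F11 | CC1=CC(=O)C(c3cc(CC[C@](C)(O)CC/C=C(\C)CC/C=C(/C)C(=O)OC)c(C)cc3O)=CC12CC[C@](C)(CC/C=C(\C)CC/C=C(/C)C(=O)OC)O2
F13 | step 18 | (R)-arylstannane, trimethylstannyl analogue of 15 | Cc1cc(O[Si](C(C)C)(C(C)C)C(C)C)c([Sn](C)(C)C)cc1CC[C@](C)(O[Si](CC)(CC)CC)CC/C=C(\C)CC/C=C(/C)C(=O)OC
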